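**Retrosynthetic overview**
1. The C14=C15′ (E)-enal is made last, by a directed aldol condensation of two C20 aldehydes that differ only at C5. The left half is a trans-decalin and acts as donor; the right half is a cis-decalin (5β-H) and acts as acceptor. A C15=N bond (cyclohexylimine) fixes the donor role. Both aldehyde C15–O bonds are made from inert vinyl groups by aldehyde-selective Wacker oxidation.
2. C9 and the 8(17)-methylene of each half come from a C17–heteroatom bond followed by allylic transposition. On the left a C17–N bond (allylic amination, diazene retro-ene) puts H on C9α. On the right a C17–O bond (SN2′ Mitsunobu picolinate, then copper anti-SN2′) puts C11 on C9β.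
3. Ring B is the carvone ring and is present from the start: (R)-carvone on the left, (S)-carvone on the right. The isopropenyl group steers the Mukaiyama–Michael step (C4–C5) and is then excised.
4. Ring A is stapled on with ClCH2CH2CH2I. On the left, C10 is alkylated first (intermolecular, anti) and C3–C4 is closed late, which gives the trans fusion. On the right, C4 is alkylated first and C1–C10 is closed early (intramolecular, syn), which gives the cis fusion.
5. C18 comes from a late enolate methylation. The side chain C11–C16, including C13, comes from (S)-β-citronellene.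

Convention and assumption: labdane numbering is used for every intermediate, β is the face of the C10 methyl (C20), and primed atoms belong to the right half. The SMILES is taken literally, so the two decalins differ at C5.

Step 1
Reactants: 1 tert-butyl acetate
Product: 2 1-tert-butoxy-1-(tert-butyldimethylsilyloxy)ethene
Conditions: LiN(iPr)2, THF, −78 °C; TBSCl, DMPU, −78 → 23 °C
Reagents that add atoms: tert-butyldimethylsilyl chloride, CC(C)(C)[Si](C)(C)Cl
Why: O-silylation of the lithium ester enolate (ketene silyl acetal formation) gives the Michael donor that carries C4 and C19.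

Step 2
Reactants: 3 (S)-β-citronellene
Product: 5 (S)-4-methylhex-5-enoic acid, via (S)-4-methylhex-5-enal 4 (not isolated)
Conditions: O3 (1.0 equiv), MeCN/H2O 9:1, 0 °C; then NaClO2, NaH2PO4, 0 → 23 °C
Reagents that add atoms: ozone, [O-][O+]=O; sodium chlorite, [Na+].[O-]Cl=O
Why: Chemoselective ozonolysis cleaves the electron-rich trisubstituted alkene much faster than the vinyl group, and Pinnick-type chlorite oxidation of the aldehyde gives the acid with C13 untouched.

Step 3
Reactants: 5 (S)-4-methylhex-5-enoic acid
Product: 6 (S)-5-iodo-3-methylpent-1-ene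
Conditions: PhI(OAc)2, I2, cyclohexane, hν, reflux
Reagents that add atoms: iodine, II
Why: Radical iododecarboxylation (Hunsdiecker type, Suárez conditions) removes the surplus carbon, the 4-pentenyl radical does not cyclise, and C13 is not involved.

Step 4
Reactants: 7 (R)-carvone; 2 ketene silyl acetal
Product: 8 left silyl enol ether (9-OTBS; Δ9(10); 5β-CH2CO2tBu; 7α-isopropenyl)
Conditions: HNTf2 (1 mol %), CH2Cl2, −78 °C
Reagents that add atoms: none
Why: In this silylium-catalysed Mukaiyama–Michael addition, axial attack anti to the C7 isopropenyl group sets C5 and stores the enolate regiospecifically as its silyl enol ether.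

Step 5
Reactants: 8 left silyl enol ether; 9 1-chloro-3-iodopropane
Product: 10 left quaternary ketone (10β-methyl; 10α-(3-chloropropyl); 7α-isopropenyl)
Conditions: BnMe3NF, 4 Å sieves, THF, −20 → 23 °C
Reagents that add atoms: none
Why: In this fluoride-triggered regiospecific enolate alkylation, only the iodide end reacts and it enters anti to the C5 substituent, so C10 is set with C1 trans to C4 (the trans-fusion relationship).

Step 6
Reactants: 10 left quaternary ketone
Product: 12 left ketone without isopropenyl group, via methoxy hydroperoxide 11 (not isolated)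
Conditions: O3, MeOH, −78 °C; then FeSO4·7H2O, PhSH, −78 → 23 °C
Reagents that add atoms: none
Why: In this hydrodealkenylation, divalent iron reduces the peroxide, the alkoxy radical undergoes β-scission, and the C7 radical takes H from the thiol, which removes the used-up control element.

Step 7
Reactants: 12 left ketone
Product: 13 left 8-methylene ketone
Conditions: (CH2O)n, N-methylanilinium trifluoroacetate, THF, reflux
Reagents that add atoms: formaldehyde (as paraformaldehyde), C=O
Why: Mannich-type α-methylenation can occur only at C8 because C10 is quaternary, and it installs C17.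

Step 8
Reactants: 13 left 8-methylene ketone; 6 (S)-5-iodo-3-methylpent-1-ene
Product: 16 left tertiary allylic methyl carbonate, via alkyllithium 14 (not isolated), via lithium alkoxide 15 (not isolated)
Conditions: 6, t-BuLi (2 equiv), Et2O/pentane, −78 °C; 13, −78 °C; ClCO2Me, −78 → 0 °C
Reagents that add atoms: methyl chloroformate, COC(=O)Cl
Why: After iodine–lithium exchange the alkyllithium adds 1,2 to the enone from the α face (axial, anti to the axial C10 methyl), and the alkoxide is acylated in the same flask.

Step 9
Reactants: 16 left tertiary allylic methyl carbonate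
Product: 19 left monocyclic chloro ester (8(17)-methylene; 9α-H), via N-allyl sulfonylhydrazone 17 (not isolated), via allylic diazene 18 (not isolated)
Conditions: Pd2(dba)3·CHCl3 (2.5 mol %), PPh3, N-isopropylidene-N′-(2-nitrobenzenesulfonyl)hydrazine, THF, 23 °C; then CF3CH2OH/H2O, 23 °C
Reagents that add atoms: none
Why: Tsuji–Trost allylic amination at the unhindered primary terminus makes the C17–N bond, and after unmasking the allylic diazene rearrangement (retro-ene loss of N2) delivers H to C9 on the α face opposite the pseudo-axial C10 methyl, which sets C9 and the exocyclic methylene together.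

Step 10
Reactants: 19 left monocyclic chloro ester
Product: 21 tert-butyl (13S)-labda-8(17),14-dien-19-oate, via C4-H trans-decalin ester 20 (not isolated)
Conditions: LiN(iPr)2 (1.1 equiv), THF/DMPU, −78 → 40 °C; recool, LiN(iPr)2 (1.3 equiv), MeI, −78 → 0 °C
Reagents that add atoms: iodomethane, CI
Why: A 6-exo-tet ester enolate alkylation closes ring A as the trans-decalin already fixed by C5 and C10, and the second enolate is methylated from the equatorial α face because axial C20 shields the β face, so C4 carries the axial ester.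

Step 11
Reactants: 21 tert-butyl (13S)-labda-8(17),14-dien-19-oate
Product: 22 tert-butyl (13S)-15-oxolabd-8(17)-en-19-oate
Conditions: PdCl2(PhCN)2 (12 mol %), CuCl2·2H2O (12 mol %), AgNO2 (6 mol %), O2 (1 atm), t-BuOH/MeNO2 15:1, 23 °C
Reagents that add atoms: dioxygen, O=O
Why: The nitrite-modified aldehyde-selective Wacker oxidation forms the C15–O bond at the terminal carbon of the monosubstituted alkene only, and the hindered 1,1-disubstituted alkene stays inert.

Step 12
Reactants: 22 left aldehyde
Product: 23 left N-cyclohexyl aldimine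
Conditions: cyclohexylamine, 4 Å sieves, Et2O, 0 → 23 °C
Reagents that add atoms: cyclohexylamine, NC1CCCCC1
Why: Imine condensation forms the C15=N bond that marks this half, and only this half, as the nucleophile of the crossed aldol step.

Step 13
Reactants: 24 (S)-carvone; 2 ketene silyl acetal
Product: 25 right silyl enol ether (enantiomer of 8; 5α-CH2CO2tBu; 7β-isopropenyl)
Conditions: HNTf2 (1 mol %), CH2Cl2, −78 °C
Reagents that add atoms: none
Why: This Mukaiyama–Michael addition anti to the 7β-isopropenyl group places C4′ on the α face and so sets the 5′β-H centre.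

Step 14
Reactants: 25 right silyl enol ether; 9 1-chloro-3-iodopropane
Product: 26 right C4-alkylated silyl enol ether (C4 epimers)
Conditions: LiN(iPr)2, THF, −78 °C; 9, DMPU, −78 → −20 °C
Reagents that add atoms: none
Why: This ester enolate alkylation proceeds while the ketone stays masked as its silyl enol ether, and the C4 configuration is irrelevant because it is erased in step 21.

Step 15
Reactants: 26 right C4-alkylated silyl enol ether
Product: 27 right cis-decalone (7β-isopropenyl; C4 epimers)
Conditions: BnMe3NF, 4 Å sieves, THF, 23 → 50 °C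
Reagents that add atoms: none
Why: In this fluoride-triggered intramolecular enolate alkylation the tether hangs from the α-oriented C4′ and reaches C10′ only from the α face, so ring A closes cis-fused with C20′ β.

Step 16
Reactants: 27 right cis-decalone
Product: 29 right cis-decalone without isopropenyl group, via methoxy hydroperoxide 28 (not isolated)
Conditions: O3, MeOH, −78 °C; then FeSO4·7H2O, PhSH, −78 → 23 °C
Reagents that add atoms: none
Why: Hydrodealkenylation proceeds as in step 6, and the isopropenyl group is the only alkene present.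

Step 17
Reactants: 29 right cis-decalone
Product: 30 right 8-methylene ketone
Conditions: (CH2O)n, N-methylanilinium trifluoroacetate, THF, reflux
Reagents that add atoms: formaldehyde (as paraformaldehyde), C=O
Why: Mannich-type α-methylenation occurs at the only enolisable position next to the ketone and installs C17′.

Step 18
Reactants: 30 right 8-methylene ketone
Product: 31 right allylic alcohol (9-OH; either epimer serves)
Conditions: NaBH4, CeCl3·7H2O, MeOH, −78 → 0 °C
Reagents that add atoms: none
Why: Luche reduction gives clean 1,2-reduction of the exocyclic enone, and the carbinol centre is lost in the next step.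

Step 19
Reactants: 31 right allylic alcohol
Product: 32 right primary allylic picolinate (Δ8(9); C17-O)
Conditions: picolinic acid, PPh3, DIAD, toluene, 0 → 23 °C
Reagents that add atoms: picolinic acid, OC(=O)c1ccccn1
Why: In this Mitsunobu esterification direct displacement at the neopentyl C9′ is blocked, so the carboxylate attacks the open methylene terminus in the SN2′ sense, which forms the C17′–O bond and moves the alkene to C8′=C9′.

Step 20
Reactants: 32 right primary allylic picolinate; 6 (S)-5-iodo-3-methylpent-1-ene
Product: 34 right C4-H cis-decalin ester bearing the side chain (8(17)-methylene; 9β-chain), via alkylmagnesium iodide 33 (not isolated)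
Conditions: 6, Mg, Et2O, 23 °C; then 32, CuBr·SMe2 (20 mol %), THF, −40 → 0 °C
Reagents that add atoms: none
Why: Proposed new method: copper-catalysed anti-SN2′ alkylation of a primary allylic picolinate whose γ-carbon is a ring CH flanked by a quaternary centre, using an alkene-bearing primary alkylmagnesium iodide; magnesium chelation by the pyridine nitrogen and carbonyl oxygen activates the freely rotating leaving group, the alkylcopper species adds to C9′ on the convex β face because the pseudo-axial C1′–C10′ bond of the favoured cis-octalin half-chair shields the α face, and reductive elimination forges C9′–C11′ while the alkene shifts to C8′=C17′, so the bond, the C9′ centre and the exocyclic methylene arise together; the closest known reaction type is picolinate-directed copper-mediated SN2′ allylic substitution of secondary acyclic and simple cyclic substrates.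

Step 21
Reactants: 34 right C4-H cis-decalin ester
Product: 35 tert-butyl (5β,13S)-labda-8(17),14-dien-19-oate
Conditions: LiN(iPr)2, THF/DMPU, −78 °C; MeI, −78 → 0 °C
Reagents that add atoms: iodomethane, CI
Why: In this ester enolate methylation, allylic 1,3-strain forces H5′ into the enolate plane, which selects the conformer with C20′ axial on ring A, so MeI enters from the equatorial α face and C19′ ends up β, cis to H5′ and C20′.

Step 22
Reactants: 35 tert-butyl (5β,13S)-labda-8(17),14-dien-19-oate
Product: 36 tert-butyl (5β,13S)-15-oxolabd-8(17)-en-19-oate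
Conditions: PdCl2(PhCN)2 (12 mol %), CuCl2·2H2O (12 mol %), AgNO2 (6 mol %), O2 (1 atm), t-BuOH/MeNO2 15:1, 23 °C
Reagents that add atoms: dioxygen, O=O
Why: The aldehyde-selective Wacker oxidation forms the C15′–O bond on the vinyl group only, as in step 11.

Step 23
Reactants: 23 left N-cyclohexyl aldimine; 36 right aldehyde
Product: 39 di-tert-butyl ester of the target, via lithio enamide 37 (not isolated), via lithium aldolate 38 (not isolated)
Conditions: LiN(iPr)2, THF, −78 → 0 °C; 36, −78 °C; then aq. oxalic acid, THF, 23 °C
Reagents that add atoms: water, O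
Why: In this Wittig directed aldol reaction only the metallated imine can be the nucleophile, and acid hydrolysis with dehydration gives the thermodynamically favoured (E)-2-alkylenal (CHO trans to C14′).

Step 24
Reactants: 39 di-tert-butyl ester of the target
Product: 41 target diacid CNP0229303.1, via bis(trimethylsilyl) ester 40 (not isolated)
Conditions: Me3SiOTf, 2,6-lutidine, CH2Cl2, 0 → 23 °C; then pH 5 aqueous buffer
Reagents that add atoms: none
Why: Silyl triflate-induced alkyl–oxygen cleavage of both tert-butyl esters works at hindered acyl carbons, and the buffered medium avoids the protic acid that would isomerise the exocyclic alkenes.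

**Compound list**
1 | tert-butyl acetate | CC(=O)OC(C)(C)C | starting material
2 | 1-tert-butoxy-1-(tert-butyldimethylsilyloxy)ethene | C=C(OC(C)(C)C)O[Si](C)(C)C(C)(C)C | intermediate
3 | (S)-β-citronellene, (3S)-3,7-dimethylocta-1,6-diene | C=C[C@@H](C)CCC=C(C)C | starting material
4 | (S)-4-methylhex-5-enal | C=C[C@@H](C)CCC=O | intermediate
5 | (S)-4-methylhex-5-enoic acid | C=C[C@@H](C)CCC(=O)O | intermediate
6 | (S)-5-iodo-3-methylpent-1-ene | C=C[C@@H](C)CCI | intermediate
7 | (R)-carvone | O=C1C[C@H](C(C)=C)CC=C1C | starting material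
8 | left silyl enol ether (9-OTBS, Δ9(10), 5β-CH2CO2tBu, 7α-isopropenyl) | CC1=C(O[Si](C)(C)C(C)(C)C)C[C@H](C(C)=C)C[C@H]1CC(=O)OC(C)(C)C | intermediate
9 | 1-chloro-3-iodopropane | ClCCCI | starting material
10 | left quaternary ketone (9-oxo, 10β-Me, 10α-(3-chloropropyl), 5β-CH2CO2tBu, 7α-isopropenyl) | O=C1C[C@H](C(C)=C)C[C@@H](CC(=O)OC(C)(C)C)[C@]1(C)CCCCl | intermediate
11 | left methoxy hydroperoxide (7α-C(Me)(OMe)OOH) | O=C1C[C@H](C(C)(OC)OO)C[C@@H](CC(=O)OC(C)(C)C)[C@]1(C)CCCCl | intermediate
12 | left ketone without isopropenyl group | O=C1CCC[C@@H](CC(=O)OC(C)(C)C)[C@]1(C)CCCCl | intermediate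
13 | left 8-methylene ketone | O=C1C(=C)CC[C@@H](CC(=O)OC(C)(C)C)[C@]1(C)CCCCl | intermediate
14 | (S)-3-methylpent-4-enyllithium | [Li]CC[C@H](C)C=C | intermediate
15 | left lithium alkoxide (9β-OLi, 9α-chain) | [Li]O[C@@]1(CC[C@H](C)C=C)C(=C)CC[C@@H](CC(=O)OC(C)(C)C)[C@]1(C)CCCCl | intermediate
16 | left tertiary allylic methyl carbonate | COC(=O)O[C@@]1(CC[C@H](C)C=C)C(=C)CC[C@@H](CC(=O)OC(C)(C)C)[C@]1(C)CCCCl | intermediate
17 | left N-allyl sulfonylhydrazone (C17–N, Δ8(9)) | CC(C)=NN(CC1=C(CC[C@H](C)C=C)[C@@](C)(CCCCl)[C@H](CC(=O)OC(C)(C)C)CC1)S(=O)(=O)c1ccccc1[N+](=O)[O-] | intermediate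
18 | left allylic diazene | N=NCC1=C(CC[C@H](C)C=C)[C@@](C)(CCCCl)[C@H](CC(=O)OC(C)(C)C)CC1 | intermediate
19 | left monocyclic chloro ester (8(17)-methylene, 9α-H, 9β-chain) | C=C1CC[C@@H](CC(=O)OC(C)(C)C)[C@](C)(CCCCl)[C@H]1CC[C@H](C)C=C | intermediate
20 | left C4-H trans-decalin ester (C4 epimers) | C=C1CC[C@@H]2[C@](C)(CCCC2C(=O)OC(C)(C)C)[C@H]1CC[C@H](C)C=C | intermediate
21 | tert-butyl (13S)-labda-8(17),14-dien-19-oate | C=C1CC[C@@H]2[C@](C)(CCC[C@]2(C)C(=O)OC(C)(C)C)[C@H]1CC[C@H](C)C=C | intermediate
22 | tert-butyl (13S)-15-oxolabd-8(17)-en-19-oate | C=C1CC[C@@H]2[C@](C)(CCC[C@]2(C)C(=O)OC(C)(C)C)[C@H]1CC[C@H](C)CC=O | intermediate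
23 | N-cyclohexyl aldimine of 22 | C=C1CC[C@@H]2[C@](C)(CCC[C@]2(C)C(=O)OC(C)(C)C)[C@H]1CC[C@H](C)C/C=N/C1CCCCC1 | intermediate
24 | (S)-carvone | O=C1C[C@@H](C(C)=C)CC=C1C | starting material
25 | right silyl enol ether (5α-CH2CO2tBu, 7β-isopropenyl) | CC1=C(O[Si](C)(C)C(C)(C)C)C[C@@H](C(C)=C)C[C@@H]1CC(=O)OC(C)(C)C | intermediate
26 | right C4-(3-chloropropyl) silyl enol ether (C4 epimers) | CC1=C(O[Si](C)(C)C(C)(C)C)C[C@@H](C(C)=C)C[C@@H]1C(CCCCl)C(=O)OC(C)(C)C | intermediate
27 | right cis-decalone (5β-H, 10β-Me, 7β-isopropenyl, C4 epimers) | O=C1C[C@@H](C(C)=C)C[C@H]2[C@]1(C)CCCC2C(=O)OC(C)(C)C | intermediate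
28 | right methoxy hydroperoxide | O=C1C[C@@H](C(C)(OC)OO)C[C@H]2[C@]1(C)CCCC2C(=O)OC(C)(C)C | intermediate
29 | right cis-decalone without isopropenyl group | O=C1CCC[C@H]2[C@]1(C)CCCC2C(=O)OC(C)(C)C | intermediate
30 | right 8-methylene ketone | O=C1C(=C)CC[C@H]2[C@]1(C)CCCC2C(=O)OC(C)(C)C | intermediate
31 | right allylic alcohol (9-OH epimers) | OC1C(=C)CC[C@H]2[C@]1(C)CCCC2C(=O)OC(C)(C)C | intermediate
32 | right primary allylic picolinate (Δ8(9)) | O=C(OCC1=C[C@@]2(C)CCCC(C(=O)OC(C)(C)C)[C@H]2CC1)c1ccccn1 | intermediate
33 | (S)-3-methylpent-4-enylmagnesium iodide | I[Mg]CC[C@H](C)C=C | intermediate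
34 | right C4-H cis-decalin ester with side chain (9α-H, C4 epimers) | C=C[C@@H](C)CC[C@H]1C(=C)CC[C@H]2[C@]1(C)CCCC2C(=O)OC(C)(C)C | intermediate
35 | tert-butyl (5β,13S)-labda-8(17),14-dien-19-oate | C=C[C@@H](C)CC[C@H]1C(=C)CC[C@H]2[C@]1(C)CCC[C@]2(C)C(=O)OC(C)(C)C | intermediate
36 | tert-butyl (5β,13S)-15-oxolabd-8(17)-en-19-oate | O=CC[C@@H](C)CC[C@H]1C(=C)CC[C@H]2[C@]1(C)CCC[C@]2(C)C(=O)OC(C)(C)C | intermediate
37 | lithio enamide of 23 | C=C1CC[C@@H]2[C@](C)(CCC[C@]2(C)C(=O)OC(C)(C)C)[C@H]1CC[C@H](C)/C=C/N([Li])C1CCCCC1 | intermediate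
38 | lithium aldolate (β-oxido imine, C14/C15′ epimers) | C=C1CC[C@@H]2[C@](C)(CCC[C@]2(C)C(=O)OC(C)(C)C)[C@H]1CC[C@H](C)C(C=NC1CCCCC1)C(O[Li])C[C@@H](C)CC[C@H]1C(=C)CC[C@H]2[C@]1(C)CCC[C@]2(C)C(=O)OC(C)(C)C | intermediate
39 | di-tert-butyl ester of the target | C=C1CC[C@@H]2[C@](C)(CCC[C@]2(C)C(=O)OC(C)(C)C)[C@H]1CC[C@H](C)/C(C=O)=C\C[C@@H](C)CC[C@H]1C(=C)CC[C@H]2[C@]1(C)CCC[C@]2(C)C(=O)OC(C)(C)C | intermediate
40 | bis(trimethylsilyl) ester of the target | C=C1CC[C@@H]2[C@](C)(CCC[C@]2(C)C(=O)O[Si](C)(C)C)[C@H]1CC[C@H](C)/C(C=O)=C\C[C@@H](C)CC[C@H]1C(=C)CC[C@H]2[C@]1(C)CCC[C@]2(C)C(=O)O[Si](C)(C)C | intermediate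
41 | CNP0229303.1 | C=C1CC[C@@H]2[C@](C)(CCC[C@]2(C)C(=O)O)[C@H]1CC[C@H](C)/C(C=O)=C\C[C@@H](C)CC[C@H]1C(=C)CC[C@H]2[C@]1(C)CCC[C@]2(C)C(=O)O | target

**Step count**
- Total steps: 24.
- Longest linear sequence: 13 (steps 1 and 13–24).

**Three steps most likely to fail**

Step 20 (the new step). The risks are α-attack at C17′ or acyl attack by the Grignard reagent. The fallback uses known chemistry and sets out from 32.
- Methanolysis (K2CO3, MeOH) gives the allylic alcohol F1.
- Esterification of F1 with acid 5 (EDC·HCl, DMAP) gives the allyl ester F2.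
- Ireland–Claisen rearrangement (KN(SiMe3)2, Me3SiCl, THF, −78 → 23 °C) makes C9′–C11′ on the convex β face with the same alkene shift and gives the C11′-carboxylic acid F3.
- Organic-photoredox hydrodecarboxylation (9-mesityl-10-methylacridinium tetrafluoroborate, PhSSPh, iPr2NEt, CF3CH2OH, blue light) removes the tether carbon and returns to 34.

Step 5. The risk is building the quaternary centre with an unactivated alkyl iodide. The fallback sets out from 8 and brings the three carbons in as an activated allyl group.
- Allyl iodide under the same fluoride release gives the allyl ketone F4.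
- 9-BBN hydroborates only the monosubstituted alkene, and NaBO3·4H2O then gives the primary alcohol F5.
- Appel chlorination (PPh3, CCl4) returns to 10.

Step 9. The risks are ionisation of the hindered carbonate and the timing of the diazene step. The fallback sets out from 16 and replaces the nitrogen relay by hydride. Tsuji–Mandai hydrogenolysis (Pd2(dba)3·CHCl3, PBu3, HCO2H/Et3N, THF) transfers formate hydride to the more substituted allyl terminus C9. It leads directly to 19 without any new compound.

**Further compounds**
F1 | step 20 | right allylic alcohol (C17-OH, Δ8(9)) | OCC1=C[C@@]2(C)CCCC(C(=O)OC(C)(C)C)[C@H]2CC1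
F2 | step 20 | (S)-4-methylhex-5-enoate of F1 | C=C[C@@H](C)CCC(=O)OCC1=C[C@@]2(C)CCCC(C(=O)OC(C)(C)C)[C@H]2CC1
F3 | step 20 | Ireland–Claisen acid (C11-CO2H, C11 epimers) | C=C[C@@H](C)CC(C(=O)O)[C@H]1C(=C)CC[C@H]2[C@]1(C)CCCC2C(=O)OC(C)(C)C
F4 | step 5 | left 10α-allyl ketone | O=C1C[C@H](C(C)=C)C[C@@H](CC(=O)OC(C)(C)C)[C@]1(C)CC=C
F5 | step 5 | left 10α-(3-hydroxypropyl) ketone | O=C1C[C@H](C(C)=C)C[C@@H](CC(=O)OC(C)(C)C)[C@]1(C)CCCO
F0 | step 9 | none | none
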